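**Retrosynthetic overview**

1. Numbering is terpenoid style. Ring A is C1–C5 plus C10, and ring B is C5–C10. C1 bears OH, C3 bears Cl, C4 bears methyl and the side chain, C8 bears the ester, C9 bears the formyl group (C11), and C10 bears the angular methyl. β is the face of the C10 methyl and α is the opposite face.
2. The endgame is functional-group work only. The C9 formyl group comes from its dimethyl acetal. The (E)-allylic tertiary alcohol comes from a 4-methylpent-3-enyl chain by epoxide, selenide and selenoxide elimination. The C7=C8 enoate comes from the C6=C7 isomer with base. The axial C1–OH comes from a C1 ketone masked as a dithiane.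
3. The enabling feature is ring B. It is a cyclohexene with the ester carbon C8 next to the formyl-bearing C9, and it shares C5–C10 with ring A. With its double bond at C6=C7 it is a Diels–Alder retron: diene C5=C6–C7=C8(CO2Me) plus dienophile C9=C10 (an E-enal carrying the C10 methyl). The four ring A atoms C4–C3–C2–C1 already join the two.
4. The key disconnection cuts C8–C9 and C5–C10 together, as an intramolecular Diels–Alder reaction of an acyclic trienal. Rings A and B form in the same step, and no carbocycle exists before it.
5. The trienal comes from nerol (C2–C4, 4-methyl, side chain), trimethylsilylacetylene and methyl acrylate (C5–C8, ester), and prenyl acetate (C1, C9–C11, 10-methyl). The bonds and centres are made by epoxide/alkynylalane opening (C4), dithiane anion/epoxide union (C1–C2), Appel inversion (C3–Cl) and hydrozirconation/Heck (diene).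

Key step: step 14

**Route**

Step 1
Reactants: 1 nerol [(2Z)-3,7-dimethylocta-2,6-dien-1-ol]
Product: 2 (2R,3S)-2,3-epoxynerol
Conditions: Ti(OiPr)4 (cat.), D-(−)-diisopropyl tartrate (cat.), t-BuOOH, 4 Å MS, CH2Cl2, −20 °C
Reagents that add atoms: tert-butyl hydroperoxide, CC(C)(C)OO
Why: Sharpless asymmetric epoxidation is hydroxyl-directed, so only the allylic alkene reacts, and the D-(−)-tartrate should deliver oxygen to the face that gives 2R,3S, which fixes the future C3 and C4.

Step 2
Reactants: 2 (2R,3S)-2,3-epoxynerol; 3 trimethylsilylacetylene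
Product: 6 (2S,3S)-3,7-dimethyl-3-[(trimethylsilyl)ethynyl]oct-6-ene-1,2-diol, via lithium acetylide 4 (not isolated), via alkynylalane 5 (not isolated)
Conditions: 3, n-BuLi, toluene, 0 °C; Et2AlCl, 0 °C; then 2, 0 °C → rt; H2O work-up
Reagents that add atoms: none
Why: In this organoaluminium opening of a 2,3-epoxy alcohol the aluminium alkoxide activates the oxirane and the alkynyl group attacks the tertiary carbon with inversion, which sets the all-carbon quaternary centre (future C4) while the carbinol carbon keeps its configuration.

Step 3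
Reactants: 6 (2S,3S)-3,7-dimethyl-3-[(trimethylsilyl)ethynyl]oct-6-ene-1,2-diol
Product: 8 (2S)-2-[(3S)-3,7-dimethyl-1-(trimethylsilyl)oct-6-en-1-yn-3-yl]oxirane, via primary tosylate 7 (not isolated)
Conditions: NaH (2.2 equiv), N-tosylimidazole (1.0 equiv), THF, 0 °C → rt
Reagents that add atoms: none
Why: Selective sulfonylation of the primary alkoxide is followed by intramolecular Williamson closure, and the C–O bond of the secondary carbinol is never broken, so its configuration is retained.

Step 4
Reactants: 9 prenyl acetate (3-methylbut-2-en-1-yl acetate)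
Product: 10 (2E)-4-acetoxy-2-methylbut-2-enal
Conditions: SeO2, 1,4-dioxane, 80 °C
Reagents that add atoms: selenium dioxide, O=[Se]=O
Why: Riley allylic oxidation (ene reaction, then [2,3]-shift) selects the (E)-methyl group of the trisubstituted alkene and should give the E-enal.

Step 5
Reactants: 10 (2E)-4-acetoxy-2-methylbut-2-enal
Product: 11 (2E)-3-(1,3-dithian-2-yl)but-2-en-1-yl acetate
Conditions: HS(CH2)3SH, BF3·OEt2 (cat.), CH2Cl2, −20 °C
Reagents that add atoms: propane-1,3-dithiol, SCCCS
Why: Lewis acid-catalysed dithioacetalisation of an α-branched enal proceeds by 1,2-attack and leaves the alkene geometry untouched.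

Step 6
Reactants: 11 (2E)-3-(1,3-dithian-2-yl)but-2-en-1-yl acetate
Product: 12 (2E)-3-(1,3-dithian-2-yl)but-2-en-1-ol
Conditions: K2CO3 (cat.), MeOH, rt
Reagents that add atoms: none
Why: Base-catalysed transesterification removes the acetate without touching the dithiane or the alkene.

Step 7
Reactants: 12 (2E)-3-(1,3-dithian-2-yl)but-2-en-1-ol; 8 (2S)-2-[(3S)-3,7-dimethyl-1-(trimethylsilyl)oct-6-en-1-yn-3-yl]oxirane
Product: 14 (2E)-3-{2-[(2R,3S)-2-hydroxy-3,7-dimethyl-3-[(trimethylsilyl)ethynyl]oct-6-en-1-yl]-1,3-dithian-2-yl}but-2-en-1-ol, via dilithio dithiane 13 (not isolated)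
Conditions: 12, n-BuLi (2.1 equiv), THF–DMPU, −78 → −25 °C; then 8, −25 → 0 °C; H2O
Reagents that add atoms: none
Why: In this Corey–Seebach umpolung the lithium alkoxide cannot leave (so no 1,4-elimination) and keeps charge off the γ-carbon, so the dithiane carbanion opens the monosubstituted oxirane at CH2 by SN2 and the carbinol stereocentre is untouched.

Step 8
Reactants: 14 (coupled diol)
Product: 15 primary tert-butyldimethylsilyl ether of 14 (secondary carbinol R free, quaternary carbon S)
Conditions: TBSCl (1.05 equiv), imidazole, CH2Cl2, 0 °C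
Reagents that add atoms: tert-butyldimethylsilyl chloride, CC(C)(C)[Si](C)(C)Cl
Why: Silylation should select the unhindered primary allylic hydroxyl over the secondary hydroxyl next to the quaternary carbon.

Step 9
Reactants: 15 (silyl ether with free secondary carbinol)
Product: 16 secondary chloride (C–Cl carbon S, quaternary carbon S; O-TBS, C-TMS and dithiane retained)
Conditions: PPh3, CCl4, MeCN, 60 °C
Reagents that add atoms: carbon tetrachloride, ClC(Cl)(Cl)Cl
Why: In the Appel reaction the alkoxyphosphonium ion is displaced by chloride with inversion (R carbinol to S chloride); such displacements next to a quaternary carbon bearing methyl and an unsaturated group have close precedent, the slim alkynyl group leaves the backside open, and the reagent does not oxidise sulfur.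

Step 10
Reactants: 16 (secondary chloride)
Product: 17 (2E)-3-{2-[(2S,3S)-2-chloro-3-ethynyl-3,7-dimethyloct-6-en-1-yl]-1,3-dithian-2-yl}but-2-en-1-ol
Conditions: TBAF (2.5 equiv), THF, 0 °C → rt
Reagents that add atoms: none
Why: Fluoride-induced desilylation removes the O-silyl and the C-silyl group in one operation, and the hindered secondary chloride should be inert to fluoride.

Step 11
Reactants: 17 (terminal alkyne)
Product: 19 (2E)-3-{2-[(2S,3S)-2-chloro-3-[(E)-2-iodoethenyl]-3,7-dimethyloct-6-en-1-yl]-1,3-dithian-2-yl}but-2-en-1-ol, via vinylzirconocene 18 (not isolated)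
Conditions: Cp2Zr(H)Cl (2.5 equiv), THF, rt; then I2, 0 °C; H2O
Reagents that add atoms: iodine, II
Why: Hydrozirconation is a syn addition that places zirconium on the terminal carbon, iodinolysis proceeds with retention to give the E-vinyl iodide, one equivalent of hydride is consumed by the hydroxyl group, and trisubstituted alkenes do not react.

Step 12
Reactants: 19 (E-vinyl iodide); 20 methyl acrylate
Product: 21 methyl (2E,4E,6S,7S)-7-chloro-8-{2-[(2E)-4-hydroxybut-2-en-2-yl]-1,3-dithian-2-yl}-6-methyl-6-(4-methylpent-3-en-1-yl)octa-2,4-dienoate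
Conditions: Pd(OAc)2 (cat.), Bu4NCl, K2CO3, DMF, 40 °C
Reagents that add atoms: none
Why: The Heck reaction keeps the vinyl iodide geometry, and syn insertion followed by syn β-hydride elimination should give the 2E,4E-dienoate under silver-free conditions that spare the dithiane.

Step 13
Reactants: 21 (dienoate allylic alcohol)
Product: 22 methyl (2E,4E,6S,7S)-7-chloro-6-methyl-6-(4-methylpent-3-en-1-yl)-8-{2-[(2E)-4-oxobut-2-en-2-yl]-1,3-dithian-2-yl}octa-2,4-dienoate
Conditions: MnO2 (excess), CH2Cl2, rt
Reagents that add atoms: none
Why: Allylic alcohol oxidation with MnO2 is neutral, keeps the E geometry, and tolerates the dithiane, the chloride and the dienoate.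

Step 14
Reactants: 22 (acyclic trienal)
Product: 23 Diels–Alder adduct: trans-fused octalin (C6=C7) with spiro-1,3-dithiane at C1, 3β-Cl, 4β-CH3, 4α-(4-methylpent-3-enyl), 5α-H, 8β-CO2CH3, 9β-CHO, 10β-CH3
Conditions: toluene (0.005 M), BHT (cat.), 150 °C, sealed tube
Reagents that add atoms: none
Why: This is a concerted, asynchronous thermal [4+2] cycloaddition in which the (2E,4E)-dienoate C5=C6–C7=C8 adds suprafacially to the (E)-enal C9=C10; the closest known reaction type is the type 1 intramolecular Diels–Alder reaction of 1,7,9-decatrienes with a carbonyl group at the dienophile terminus, which gives trans-fused octalins through the carbonyl-endo transition state. Ring B closes as the cyclohexene of the cycloaddition (new bonds C8–C9 and C5–C10), and ring A closes in the same event as the six-membered ring formed by the four tether atoms C4–C3–C2–C1 together with C5 and C10 (fused mode, chair-like tether; a four-atom tether cannot reach the bridged mode). C9 and C10 follow from the E geometry of the enal (10-methyl and formyl cis, both β), C5 follows from the E geometry at C5=C6 combined with the formyl-endo/tether-exo arrangement (H-5 anti to the 10-methyl group, trans fusion), and C8 follows from the E geometry at C7=C8 (ester cis to formyl; this centre is erased in step 18). The endo/exo selectivity is secured by the two fully substituted tether ends, because each cis-forming chair would place a ring B carbon axial on ring A, either against the axial 4-methyl group or against the axial sulfur at C1. The π-facial selectivity is secured by C3, because of the two endo transition states only one keeps the C–Cl bond equatorial while the other sets chlorine syn-axial to the axial dithiane sulfur, so the stereocentres C3 and C4 made earlier dictate the absolute sense of all four new centres. Chemoselectivity rests on activation (the side-chain alkene is unactivated and cannot reach the diene in a small ring), and the geminal substitution at C1 and C4 (Thorpe–Ingold effect) should compensate for the electron-poor diene.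

Step 15
Reactants: 23 (Diels–Alder adduct)
Product: 24 dimethyl acetal of 23 [9β-CH(OCH3)2]
Conditions: HC(OMe)3, PPTS (cat.), MeOH, rt
Reagents that add atoms: trimethyl orthoformate, COC(OC)OC
Why: Acid-catalysed acetalisation masks the aldehyde against hydride and removes the acidity of H-9 for step 18, while the dithiane, ester and chloride are inert.

Step 16
Reactants: 24 (acetal, dithiane)
Product: 25 C1 ketone (3β-Cl, C6=C7, 8β-CO2CH3, 9β-CH(OCH3)2)
Conditions: MeI, CaCO3, MeCN–H2O (9:1), 45 °C
Reagents that add atoms: water, O
Why: Alkylative dithiane hydrolysis (S-methylation, thionium ion, water) runs under buffered neutral conditions that keep the acetal, and the equatorial chlorine is poorly aligned with the enol π-system, so β-elimination should not intervene.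

Step 17
Reactants: 25 (C1 ketone)
Product: 26 1α-alcohol (axial OH; otherwise as 25)
Conditions: LiBH(s-Bu)3, THF, −78 °C; H2O
Reagents that add atoms: none
Why: In this substrate-controlled reduction the bulky trialkylborohydride takes the equatorial (β-face) trajectory because the axial path is blocked by the syn-axial H-3, H-5 and H-9, as in the reduction of 4,4-dimethyl-3-oxo terpenoids to axial alcohols, which sets 1α-OH and spares the unconjugated ester.

Step 18
Reactants: 26 (1α-alcohol, C6=C7)
Product: 27 conjugated ester (C7=C8; 1α-OH, 3β-Cl, 9β-CH(OCH3)2)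
Conditions: DBU, toluene, 60 °C
Reagents that add atoms: none
Why: Base-mediated β,γ to α,β isomerisation through the extended ester enolate gives the thermodynamic enoate; H-9 is not acidic in the acetal, so C9 holds, and the equatorial chloride has no antiperiplanar hydrogen for E2.

Step 19
Reactants: 27 (conjugated ester)
Product: 28 side-chain epoxide of 27 (both epimers at the oxirane CH)
Conditions: mCPBA (1.05 equiv), NaHCO3, CH2Cl2, 0 °C
Reagents that add atoms: 3-chloroperoxybenzoic acid, OOC(=O)c1cccc(Cl)c1
Why: Prilezhaev epoxidation selects the electron-rich trisubstituted alkene over the enoate, and the new stereocentre is destroyed in step 20, so both epimers converge.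

Step 20
Reactants: 28 (side-chain epoxide)
Product: 31 acetal-protected target bearing the (E)-4-hydroxy-4-methylpent-2-enyl chain, via hydroxy selenide 29 (not isolated), via selenoxide 30 (not isolated)
Conditions: (PhSe)2, NaBH4, MeOH, rt → 50 °C; then 30% H2O2, THF, 0 °C → rt
Reagents that add atoms: none
Why: In this epoxide to allylic alcohol transposition the selenolate opens the oxirane at its CH carbon (SN2), and the selenoxide syn-elimination can only run toward the CH2 group, which should give the E-alkene and the tertiary alcohol.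

Step 21
Reactants: 31 (acetal-protected target)
Product: 32 target, methyl (1R,4aR,5S,6S,8S,8aS)-6-chloro-1-formyl-8-hydroxy-5-[(2E)-4-hydroxy-4-methylpent-2-en-1-yl]-5,8a-dimethyl-1,4,4a,5,6,7,8,8a-octahydronaphthalene-2-carboxylate
Conditions: PPTS (cat.), acetone–H2O (10:1), rt → 40 °C
Reagents that add atoms: water, O
Why: Mild acid-catalysed acetal hydrolysis is base-free, so the 9β-formyl group should not epimerise, and the 1α-OH is trans-disposed to C11, so no lactol can form.

**Compound list**

1 | nerol | CC(C)=CCC/C(C)=C\CO | starting material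
2 | (2R,3S)-2,3-epoxynerol | OC[C@H]1O[C@@]1(C)CCC=C(C)C | intermediate
3 | trimethylsilylacetylene | C#C[Si](C)(C)C | starting material
4 | lithium (trimethylsilyl)acetylide | [Li]C#C[Si](C)(C)C | intermediate
5 | diethyl[(trimethylsilyl)ethynyl]aluminium | CC[Al](CC)C#C[Si](C)(C)C | intermediate
6 | (2S,3S)-3,7-dimethyl-3-[(trimethylsilyl)ethynyl]oct-6-ene-1,2-diol | C[Si](C)(C)C#C[C@](C)(CCC=C(C)C)[C@H](O)CO | intermediate
7 | 1-O-tosylate of 6 | C[Si](C)(C)C#C[C@](C)(CCC=C(C)C)[C@H](O)COS(=O)(=O)c1ccc(C)cc1 | intermediate
8 | (2S)-2-[(3S)-3,7-dimethyl-1-(trimethylsilyl)oct-6-en-1-yn-3-yl]oxirane | C[Si](C)(C)C#C[C@](C)(CCC=C(C)C)[C@H]1CO1 | intermediate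
9 | prenyl acetate | CC(C)=CCOC(C)=O | starting material
10 | (2E)-4-acetoxy-2-methylbut-2-enal | CC(=O)OC/C=C(\C)C=O | intermediate
11 | (2E)-3-(1,3-dithian-2-yl)but-2-en-1-yl acetate | CC(=O)OC/C=C(\C)C1SCCCS1 | intermediate
12 | (2E)-3-(1,3-dithian-2-yl)but-2-en-1-ol | OC/C=C(\C)C1SCCCS1 | intermediate
13 | O,C-dilithio derivative of 12 | [Li]OC/C=C(\C)C1([Li])SCCCS1 | intermediate
14 | coupled diol (carbinol R, quaternary carbon S) | C[Si](C)(C)C#C[C@](C)(CCC=C(C)C)[C@H](O)CC1(SCCCS1)/C(C)=C/CO | intermediate
15 | primary TBS ether of 14 | C[Si](C)(C)C#C[C@](C)(CCC=C(C)C)[C@H](O)CC1(SCCCS1)/C(C)=C/CO[Si](C)(C)C(C)(C)C | intermediate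
16 | secondary chloride (C–Cl carbon S, quaternary carbon S) | C[Si](C)(C)C#C[C@](C)(CCC=C(C)C)[C@@H](Cl)CC1(SCCCS1)/C(C)=C/CO[Si](C)(C)C(C)(C)C | intermediate
17 | terminal alkyne with free allylic alcohol | C#C[C@](C)(CCC=C(C)C)[C@@H](Cl)CC1(SCCCS1)/C(C)=C/CO | intermediate
18 | (E)-vinylzirconocene chloride, hydroxyl held as zirconocene alkoxide | Cl[Zr](C1C=CC=C1)(C1C=CC=C1)/C=C/[C@](C)(CCC=C(C)C)[C@@H](Cl)CC1(SCCCS1)/C(C)=C/CO[Zr](Cl)(C1C=CC=C1)C1C=CC=C1 | intermediate
19 | (E)-vinyl iodide | I/C=C/[C@](C)(CCC=C(C)C)[C@@H](Cl)CC1(SCCCS1)/C(C)=C/CO | intermediate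
20 | methyl acrylate | C=CC(=O)OC | starting material
21 | (2E,4E,6S,7S)-dienoate allylic alcohol | COC(=O)/C=C/C=C/[C@](C)(CCC=C(C)C)[C@@H](Cl)CC1(SCCCS1)/C(C)=C/CO | intermediate
22 | acyclic trienal (cycloaddition precursor) | COC(=O)/C=C/C=C/[C@](C)(CCC=C(C)C)[C@@H](Cl)CC1(SCCCS1)/C(C)=C/C=O | intermediate
23 | Diels–Alder adduct (trans-octalin, C6=C7, C1 dithiane, 9β-CHO) | COC(=O)[C@H]1C=C[C@H]2[C@](C)(CCC=C(C)C)[C@@H](Cl)CC3(SCCCS3)[C@]2(C)[C@H]1C=O | intermediate
24 | dimethyl acetal of 23 | COC(=O)[C@H]1C=C[C@H]2[C@](C)(CCC=C(C)C)[C@@H](Cl)CC3(SCCCS3)[C@]2(C)[C@H]1C(OC)OC | intermediate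
25 | C1 ketone | COC(=O)[C@H]1C=C[C@H]2[C@](C)(CCC=C(C)C)[C@@H](Cl)CC(=O)[C@]2(C)[C@H]1C(OC)OC | intermediate
26 | 1α-alcohol | COC(=O)[C@H]1C=C[C@H]2[C@](C)(CCC=C(C)C)[C@@H](Cl)C[C@H](O)[C@]2(C)[C@H]1C(OC)OC | intermediate
27 | conjugated ester (C7=C8) | COC(=O)C1=CC[C@H]2[C@](C)(CCC=C(C)C)[C@@H](Cl)C[C@H](O)[C@]2(C)[C@H]1C(OC)OC | intermediate
28 | side-chain epoxide (epimers at oxirane CH) | COC(=O)C1=CC[C@H]2[C@](C)(CCC3OC3(C)C)[C@@H](Cl)C[C@H](O)[C@]2(C)[C@H]1C(OC)OC | intermediate
29 | β-hydroxy phenyl selenide | COC(=O)C1=CC[C@H]2[C@](C)(CCC([Se]c3ccccc3)C(C)(C)O)[C@@H](Cl)C[C@H](O)[C@]2(C)[C@H]1C(OC)OC | intermediate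
30 | selenoxide of 29 | COC(=O)C1=CC[C@H]2[C@](C)(CCC([Se](=O)c3ccccc3)C(C)(C)O)[C@@H](Cl)C[C@H](O)[C@]2(C)[C@H]1C(OC)OC | intermediate
31 | acetal-protected target | COC(=O)C1=CC[C@H]2[C@](C)(C/C=C/C(C)(C)O)[C@@H](Cl)C[C@H](O)[C@]2(C)[C@H]1C(OC)OC | intermediate
32 | CNP0167913.1 | COC(=O)C1=CC[C@H]2[C@](C)(C/C=C/C(C)(C)O)[C@@H](Cl)C[C@H](O)[C@]2(C)[C@H]1C=O | target

**Step count**

Total step count: 21.
Longest linear sequence: 18 (steps 1–3 and 7–21, from nerol).

**Steps most likely to fail**

**Step 14 (cycloaddition).**
- What may go wrong: the electron-poor diene may add too slowly to a β,β-disubstituted enal that sits next to the spiro dithiane. Enal isomerisation, oligomerisation or thermal loss of HCl could then overtake ring closure.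
- Fallback: it sets out from 22 and comes back at 25.
- The dithiane is removed before the cycloaddition (MeI, CaCO3, aqueous MeCN) to give the ene-dione trienal F1. Its dienophile is flanked by the formyl and the C1 keto group, so it is far more electrophilic and less crowded.
- F1 should cyclise near room temperature to the keto aldehyde F2. If needed, Me2AlCl bound to the formyl group can hold that group endo.
- Aldehyde-selective acetalisation (HC(OMe)3, PPTS, MeOH; the ketone next to C10 is too hindered to react) then gives 25.
- The price is that facial control rests only on the equatorial preference of the C–Cl bond.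

**Step 9 (chlorination).**
- What may go wrong: backside attack at a carbinol next to a quaternary carbon may be slow. Elimination to the alkene or a 1,2-shift of the activated alcohol could then compete.
- Fallback: it sets out from 6 and comes back at 17. It makes the C–Cl bond electrophilically instead of by displacement.
- NaIO4 cleavage gives the quaternary aldehyde F3.
- Wittig methoxymethylenation (Ph3P=CHOMe) gives the enol ether F4.
- Mild acid hydrolysis gives the homologated aldehyde F5.
- Enamine-catalysed α-chlorination (NCS, with the enantiomer of 2,5-diphenylpyrrolidine that delivers the R chloro aldehyde) gives the α-chloro aldehyde F6.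
- NaBH4 gives the chlorohydrin F7, and Tf2O with 2,6-lutidine gives the primary triflate F8.
- Alkylation of the dilithio dithiane 13 gives the coupled chloride F9.
- K2CO3 in MeOH removes the C-silyl group to give 17.

**Step 17 (ketone reduction).**
- What may go wrong: facial selectivity may be poor (hydride entering from the α face), or enolisation may be followed by loss of chloride.
- Fallback: it sets out from 25 and comes back at 26. It replaces substrate control by catalyst control.
- A CBS reduction is used, with (R)-2-methyl-CBS-oxazaborolidine and catecholborane in toluene at −78 °C.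
- The quaternary C10 flank acts as the large group and C2H2 as the small group, so the catalyst rather than the shape of the decalin fixes hydride delivery to the β face.
- No new compound arises (F0).

**Further compounds**

F1 | step 14 | methyl (2E,4E,6S,7S,10E)-7-chloro-6,10-dimethyl-6-(4-methylpent-3-en-1-yl)-9,12-dioxododeca-2,4,10-trienoate | COC(=O)/C=C/C=C/[C@](C)(CCC=C(C)C)[C@@H](Cl)CC(=O)/C(C)=C/C=O
F2 | step 14 | keto aldehyde (trans-octalin, C6=C7, C1 ketone, 9β-CHO) | COC(=O)[C@H]1C=C[C@H]2[C@](C)(CCC=C(C)C)[C@@H](Cl)CC(=O)[C@]2(C)[C@H]1C=O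
F3 | step 9 | (2S)-2,6-dimethyl-2-[(trimethylsilyl)ethynyl]hept-5-enal | C[Si](C)(C)C#C[C@](C)(CCC=C(C)C)C=O
F4 | step 9 | methyl enol ether of the homologated aldehyde (E/Z mixture) | C[Si](C)(C)C#C[C@](C)(CCC=C(C)C)C=COC
F5 | step 9 | 3,7-dimethyl-3-[(trimethylsilyl)ethynyl]oct-6-enal (quaternary centre as in 6) | C[Si](C)(C)C#C[C@](C)(CCC=C(C)C)CC=O
F6 | step 9 | (2R)-2-chloro derivative of F5 | C[Si](C)(C)C#C[C@](C)(CCC=C(C)C)[C@@H](Cl)C=O
F7 | step 9 | 2-chloro-3,7-dimethyl-3-[(trimethylsilyl)ethynyl]oct-6-en-1-ol | C[Si](C)(C)C#C[C@](C)(CCC=C(C)C)[C@@H](Cl)CO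
F8 | step 9 | primary triflate of F7 | C[Si](C)(C)C#C[C@](C)(CCC=C(C)C)[C@@H](Cl)COS(=O)(=O)C(F)(F)F
F9 | step 9 | C-trimethylsilyl derivative of 17 | C[Si](C)(C)C#C[C@](C)(CCC=C(C)C)[C@@H](Cl)CC1(SCCCS1)/C(C)=C/CO
F0 | step 17 | none | none
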